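Ring A (C1–OMe, C3–OH, C4 aroyl, C6 arylpropyl) is disconnected at C2–C3 and C3–C4: C3 comes from carbon monoxide, the other five ring carbons from a 3-pivaloyloxy-1,4-enyne. A single rhodium-catalysed [5+1] benzannulation closes ring A and, through the 1,2-shift of the ester, leaves the two resorcinol oxygens differentiated, C1–O as pivalate and C3–OH free next to the C4 ketone, with the chain para to C3–OH. The precursor is a racemic tertiary propargylic pivalate bearing a terminal alkyne, the benzyl-protected 3-arylpropyl chain and an (E)-2-aroylvinyl group; it is assembled from a 2,5-disubstituted furan by oxidative ring opening and site-selective ethynyl addition.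

Key step: step 7

Remark on the chemistry: ring A is numbered C1 (OMe), C2 (H), C3 (OH), C4 (aroyl), C5 (H), C6 (chain), ring B is the benzoyl ring and ring C the phenol ring of the propyl chain; the carbinol carbon of the precursor is carried as the racemate because it becomes aromatic C6.

Step 1
Reactants: 1 furan-2-boronic acid; 2 1-(benzyloxy)-4-bromobenzene
Product: 3 2-[4-(benzyloxy)phenyl]furan
Conditions: Pd(PPh3)4 (3 mol %), Na2CO3, DME/H2O, 80 °C
Reagents that add atoms: none
Why: Suzuki–Miyaura coupling of an aryl bromide with a 2-furylboronic acid at zerovalent palladium is routine, a modest excess of 1 offsets protodeboronation, and the benzyl ether is inert.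

Step 2
Reactants: 4 3-(4-hydroxyphenyl)propan-1-ol
Product: 5 3-[4-(benzyloxy)phenyl]propan-1-ol
Conditions: BnBr, K2CO3, acetone, reflux
Reagents that add atoms: benzyl bromide, BrCc1ccccc1
Why: Williamson etherification; K2CO3 deprotonates only the phenol, so the primary alcohol should stay free.

Step 3
Reactants: 5 3-[4-(benzyloxy)phenyl]propan-1-ol
Product: 6 1-(benzyloxy)-4-(3-bromopropyl)benzene
Conditions: CBr4, PPh3, CH2Cl2, 0 °C → rt
Reagents that add atoms: carbon tetrabromide, BrC(Br)(Br)Br
Why: Appel bromination converts the primary alcohol into the bromide under neutral conditions that leave the aryl benzyl ether untouched.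

Step 4
Reactants: 3 2-[4-(benzyloxy)phenyl]furan; 6 1-(benzyloxy)-4-(3-bromopropyl)benzene
Product: 8 2-[4-(benzyloxy)phenyl]-5-{3-[4-(benzyloxy)phenyl]propyl}furan, via 5-lithiofuran 7 (not isolated)
Conditions: n-BuLi, THF, −78 → 0 °C; then 6, DMPU, 0 °C → rt
Reagents that add atoms: none
Why: α-Lithiation of the furan at its only free α-position (C5) followed by SN2 alkylation with a primary bromide is standard furan chemistry, and aryl benzyl ethers tolerate n-BuLi for a short time at or below 0 °C.

Step 5
Reactants: 8 2-[4-(benzyloxy)phenyl]-5-{3-[4-(benzyloxy)phenyl]propyl}furan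
Product: 10 (E)-1,7-bis[4-(benzyloxy)phenyl]hept-2-ene-1,4-dione, via (Z)-enedione 9 (not isolated)
Conditions: NBS, NaHCO3, acetone/H2O, −20 °C; then pyridine, rt
Reagents that add atoms: water, O
Why: Oxidative furan ring opening (bromonium attack at a furan α-carbon, addition of water, collapse of the dihydrofuran hemiketal) should give the cis-enedione, which pyridine isomerises to the more stable trans isomer by reversible conjugate addition; the alkoxyarene rings are far less nucleophilic than the furan at −20 °C.

Step 6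
Reactants: 10 (E)-1,7-bis[4-(benzyloxy)phenyl]hept-2-ene-1,4-dione; 11 ethynylmagnesium bromide
Product: 13 racemic (E)-1,7-bis[4-(benzyloxy)phenyl]-4-ethynyl-1-oxohept-2-en-4-yl pivalate, via bromomagnesium alkoxide 12 (not isolated)
Conditions: HC≡CMgBr (1.1 equiv), THF, −78 °C; then PivCl, DMAP (cat.), −78 °C → rt
Reagents that add atoms: pivaloyl chloride, CC(C)(C)C(Cl)=O
Why: Grignard 1,2-addition of the acetylide should take place at the alkyl ketone, which is less hindered and more electrophilic than the aryl ketone deactivated by its para-benzyloxy donor, and the tertiary alkoxide is O-acylated in the same flask; the new quaternary carbinol carbon forms as a racemate without control, which is harmless because it becomes aromatic C6 in step 7.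

Step 7
Reactants: 13 racemic (E)-1,7-bis[4-(benzyloxy)phenyl]-4-ethynyl-1-oxohept-2-en-4-yl pivalate; 14 carbon monoxide
Product: 16 4-[4-(benzyloxy)benzoyl]-2-{3-[4-(benzyloxy)phenyl]propyl}-5-hydroxyphenyl pivalate, via cyclohexadienone tautomer 15 (not isolated)
Conditions: [RhCl(CO)2]2 (5 mol %), CO (80 atm), CH2Cl2, 80 °C, autoclave
Reagents that add atoms: none
Why: Monovalent rhodium activates the terminal alkyne, the pivalate carbonyl attacks the internal alkyne carbon and the ester shifts 1,2 to give a rhodium vinylcarbene, which either takes up CO to a dienylketene that undergoes 6π-electrocyclisation or closes with the (E)-alkene to a rhodacyclohexadiene that inserts CO and reductively eliminates, both paths leading to cyclohexadienone 15, which enolises to the phenol. The closest known reaction is the rhodium-catalysed [5+1] carbonylative benzannulation of 3-acyloxy-1,4-enynes to resorcinol monoesters; an aroyl group on the alkene terminus is not covered by that precedent and is the main uncertainty. Ring A closes in a [5+1] mode, the CO carbon (C3) being joined to the former alkyne terminus (C2) and to the aroyl-bearing alkene carbon (C4). No stereocentre results: the racemic carbinol carbon of 13 becomes aromatic C6 and the sp3 carbon of 15 is lost on tautomerisation, which the hydrogen bond between the new C3–OH and the C4 ketone should make irreversible. The step needs 1,2- rather than 1,3-acyloxy migration (the latter would lead to an allenyl ester); the terminal alkyne and the bulky tertiary pivalate secure this, and the shift in turn places the pivalate at C1, meta to the new hydroxyl, and the chain at C6, para to it.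

Step 8
Reactants: 16 4-[4-(benzyloxy)benzoyl]-2-{3-[4-(benzyloxy)phenyl]propyl}-5-hydroxyphenyl pivalate
Product: 18 [4-(benzyloxy)phenyl](5-{3-[4-(benzyloxy)phenyl]propyl}-2-hydroxy-4-methoxyphenyl)methanone, via dihydroxybenzophenone 17 (not isolated)
Conditions: K2CO3, MeOH, rt; evaporate; then MeI (1.1 equiv), K2CO3, acetone, 40 °C
Reagents that add atoms: iodomethane, CI
Why: Methanolysis (transesterification) of the activated aryl pivalate followed by Williamson O-methylation; the C3–OH is hydrogen-bonded to the ketone and far less nucleophilic, so methylation should stop at the more acidic, non-chelated C1–O, as in the well-known 4-O-methylation of 2,4-dihydroxybenzophenones.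

Step 9
Reactants: 18 [4-(benzyloxy)phenyl](5-{3-[4-(benzyloxy)phenyl]propyl}-2-hydroxy-4-methoxyphenyl)methanone
Product: 19 {2-hydroxy-5-[3-(4-hydroxyphenyl)propyl]-4-methoxyphenyl}(4-hydroxyphenyl)methanone
Conditions: H2 (1 atm), Pd/C (10 %), EtOAc/MeOH, rt
Reagents that add atoms: none
Why: Catalytic hydrogenolysis should cleave both aryl benzyl ethers, while the electron-rich, chelated diaryl ketone and the aryl methyl ether should survive at 1 atm and rt if the reaction is stopped at full conversion.

Compound list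
1 | furan-2-boronic acid | OB(O)c1ccco1 | starting material
2 | 1-(benzyloxy)-4-bromobenzene | Brc1ccc(OCc2ccccc2)cc1 | starting material
3 | 2-[4-(benzyloxy)phenyl]furan | o1cccc1-c1ccc(OCc2ccccc2)cc1 | intermediate
4 | 3-(4-hydroxyphenyl)propan-1-ol | OCCCc1ccc(O)cc1 | starting material
5 | 3-[4-(benzyloxy)phenyl]propan-1-ol | OCCCc1ccc(OCc2ccccc2)cc1 | intermediate
6 | 1-(benzyloxy)-4-(3-bromopropyl)benzene | BrCCCc1ccc(OCc2ccccc2)cc1 | intermediate
7 | {5-[4-(benzyloxy)phenyl]furan-2-yl}lithium (not isolated) | [Li]c1ccc(o1)-c1ccc(OCc2ccccc2)cc1 | intermediate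
8 | 2-[4-(benzyloxy)phenyl]-5-{3-[4-(benzyloxy)phenyl]propyl}furan | C(CCc1ccc(OCc2ccccc2)cc1)c1ccc(o1)-c1ccc(OCc2ccccc2)cc1 | intermediate
9 | (Z)-1,7-bis[4-(benzyloxy)phenyl]hept-2-ene-1,4-dione (not isolated) | O=C(/C=C\C(=O)CCCc1ccc(OCc2ccccc2)cc1)c1ccc(OCc2ccccc2)cc1 | intermediate
10 | (E)-1,7-bis[4-(benzyloxy)phenyl]hept-2-ene-1,4-dione | O=C(/C=C/C(=O)CCCc1ccc(OCc2ccccc2)cc1)c1ccc(OCc2ccccc2)cc1 | intermediate
11 | ethynylmagnesium bromide | C#C[Mg]Br | starting material
12 | bromomagnesium (E)-1,7-bis[4-(benzyloxy)phenyl]-4-ethynyl-1-oxohept-2-en-4-olate, racemic (not isolated) | C#CC(CCCc1ccc(OCc2ccccc2)cc1)(O[Mg]Br)/C=C/C(=O)c1ccc(OCc2ccccc2)cc1 | intermediate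
13 | racemic (E)-1,7-bis[4-(benzyloxy)phenyl]-4-ethynyl-1-oxohept-2-en-4-yl pivalate | C#CC(CCCc1ccc(OCc2ccccc2)cc1)(OC(=O)C(C)(C)C)/C=C/C(=O)c1ccc(OCc2ccccc2)cc1 | intermediate
14 | carbon monoxide | [C-]#[O+] | starting material
15 | racemic 4-[4-(benzyloxy)benzoyl]-6-{3-[4-(benzyloxy)phenyl]propyl}-3-oxocyclohexa-1,5-dien-1-yl pivalate (not isolated) | O=C1C=C(OC(=O)C(C)(C)C)C(CCCc2ccc(OCc3ccccc3)cc2)=CC1C(=O)c1ccc(OCc2ccccc2)cc1 | intermediate
16 | 4-[4-(benzyloxy)benzoyl]-2-{3-[4-(benzyloxy)phenyl]propyl}-5-hydroxyphenyl pivalate | CC(C)(C)C(=O)Oc1cc(O)c(C(=O)c2ccc(OCc3ccccc3)cc2)cc1CCCc1ccc(OCc2ccccc2)cc1 | intermediate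
17 | [4-(benzyloxy)phenyl](5-{3-[4-(benzyloxy)phenyl]propyl}-2,4-dihydroxyphenyl)methanone (not isolated) | Oc1cc(O)c(C(=O)c2ccc(OCc3ccccc3)cc2)cc1CCCc1ccc(OCc2ccccc2)cc1 | intermediate
18 | [4-(benzyloxy)phenyl](5-{3-[4-(benzyloxy)phenyl]propyl}-2-hydroxy-4-methoxyphenyl)methanone | COc1cc(O)c(C(=O)c2ccc(OCc3ccccc3)cc2)cc1CCCc1ccc(OCc2ccccc2)cc1 | intermediate
19 | {2-hydroxy-5-[3-(4-hydroxyphenyl)propyl]-4-methoxyphenyl}(4-hydroxyphenyl)methanone | COc1cc(O)c(C(=O)c2ccc(O)cc2)cc1CCCc1ccc(O)cc1 | target

Total step count: 9. Longest linear sequence: 8 steps (steps 2, 3, 4, 5, 6, 7, 8, 9, from 3-(4-hydroxyphenyl)propan-1-ol).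

Steps most likely to fail

Step 7. The acyloxy shift and carbonylation sequence may be diverted: the electron-poor aroyl alkene may fail to engage the carbene or ketene, so that 1,3-shift, cyclopentannulation without CO uptake or oligomerisation of the enone take over. The fallback sets out from 6 and comes back to the route at 19; it takes ring A from a resorcinol building block instead of constructing it. Alkyl–aryl Suzuki coupling of 6 with commercial (2,4-dimethoxyphenyl)boronic acid (Pd(OAc)2, P(t-Bu)2Me, KOt-Bu, tert-amyl alcohol, rt) should give 1-{3-[4-(benzyloxy)phenyl]propyl}-2,4-dimethoxybenzene F1. Friedel–Crafts acylation of F1 with commercial 4-(benzyloxy)benzoyl chloride and SnCl4 in CH2Cl2 at −20 °C should occur at the ring position para to one methoxy group and ortho to the other, giving [4-(benzyloxy)phenyl](5-{3-[4-(benzyloxy)phenyl]propyl}-2,4-dimethoxyphenyl)methanone F2; partial loss of benzyl groups here would not matter. BCl3 with pentamethylbenzene in CH2Cl2 (−78 → 0 °C) should then remove both benzyl groups and, through chelation to the ketone, only the methyl ether ortho to it, giving 19.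

Step 6. Site selectivity may be poor (attack at the aryl ketone, conjugate addition or double addition), and acylation of the hindered alkoxide may be incomplete. The fallback sets out from 6 and comes back at 13; it creates the carbinol carbon before the aryl ketone exists.
- Magnesium in THF converts 6 into {3-[4-(benzyloxy)phenyl]propyl}magnesium bromide F3.
- Addition of F3 to ethyl diethoxyacetate at −78 °C should give 5-[4-(benzyloxy)phenyl]-1,1-diethoxypentan-2-one F4.
- Ethynylmagnesium bromide 11 adds to the only ketone of F4 to give bromomagnesium 6-[4-(benzyloxy)phenyl]-3-(diethoxymethyl)hex-1-yn-3-olate F5, which is trapped with PivCl as 6-[4-(benzyloxy)phenyl]-3-(diethoxymethyl)hex-1-yn-3-yl pivalate F6.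
- Aqueous TFA in CHCl3 should unmask 6-[4-(benzyloxy)phenyl]-3-formylhex-1-yn-3-yl pivalate F7.
- Commercial 2-bromo-1-[4-(benzyloxy)phenyl]ethan-1-one and PPh3 give {2-[4-(benzyloxy)phenyl]-2-oxoethyl}triphenylphosphonium bromide F8, which aqueous NaOH converts into the stabilised ylide 1-[4-(benzyloxy)phenyl]-2-(triphenyl-λ5-phosphanylidene)ethan-1-one F9.
- Wittig olefination of F7 with F9 in toluene at 80 °C should give the (E)-enone 13.

Step 4. The SN2 alkylation of the furyllithium may be sluggish, with E2 elimination of the bromide or metalation at a benzylic OCH2 position competing. The fallback sets out from 3 and 6 and comes back at 8; it reverses the polarity and forms the bond by Negishi coupling. Bromination of 3 at the free furan α-position (NBS, DMF, −20 °C) should give 2-[4-(benzyloxy)phenyl]-5-bromofuran F10. Zinc dust and LiCl in THF convert 6 into {3-[4-(benzyloxy)phenyl]propyl}zinc bromide F11. Coupling of F10 with F11 under Pd(OAc)2/SPhos in THF at rt should give 8.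

Further compounds
F1 | step 7 | 1-{3-[4-(benzyloxy)phenyl]propyl}-2,4-dimethoxybenzene | COc1ccc(CCCc2ccc(OCc3ccccc3)cc2)c(OC)c1
F2 | step 7 | [4-(benzyloxy)phenyl](5-{3-[4-(benzyloxy)phenyl]propyl}-2,4-dimethoxyphenyl)methanone | COc1cc(OC)c(C(=O)c2ccc(OCc3ccccc3)cc2)cc1CCCc1ccc(OCc2ccccc2)cc1
F3 | step 6 | {3-[4-(benzyloxy)phenyl]propyl}magnesium bromide | Br[Mg]CCCc1ccc(OCc2ccccc2)cc1
F4 | step 6 | 5-[4-(benzyloxy)phenyl]-1,1-diethoxypentan-2-one | CCOC(OCC)C(=O)CCCc1ccc(OCc2ccccc2)cc1
F5 | step 6 | bromomagnesium 6-[4-(benzyloxy)phenyl]-3-(diethoxymethyl)hex-1-yn-3-olate, racemic | C#CC(CCCc1ccc(OCc2ccccc2)cc1)(O[Mg]Br)C(OCC)OCC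
F6 | step 6 | 6-[4-(benzyloxy)phenyl]-3-(diethoxymethyl)hex-1-yn-3-yl pivalate, racemic | C#CC(CCCc1ccc(OCc2ccccc2)cc1)(OC(=O)C(C)(C)C)C(OCC)OCC
F7 | step 6 | 6-[4-(benzyloxy)phenyl]-3-formylhex-1-yn-3-yl pivalate, racemic | C#CC(CCCc1ccc(OCc2ccccc2)cc1)(OC(=O)C(C)(C)C)C=O
F8 | step 6 | {2-[4-(benzyloxy)phenyl]-2-oxoethyl}triphenylphosphonium bromide | [Br-].O=C(C[P+](c1ccccc1)(c1ccccc1)c1ccccc1)c1ccc(OCc2ccccc2)cc1
F9 | step 6 | 1-[4-(benzyloxy)phenyl]-2-(triphenyl-λ5-phosphanylidene)ethan-1-one | O=C(C=P(c1ccccc1)(c1ccccc1)c1ccccc1)c1ccc(OCc2ccccc2)cc1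
F10 | step 4 | 2-[4-(benzyloxy)phenyl]-5-bromofuran | Brc1ccc(o1)-c1ccc(OCc2ccccc2)cc1
F11 | step 4 | {3-[4-(benzyloxy)phenyl]propyl}zinc bromide | Br[Zn]CCCc1ccc(OCc2ccccc2)cc1
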